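## Retrosynthetic overview
1. The furan–arene bond is made last. p-Benzoquinone, the reversed-polarity form of hydroquinone, is attacked by the free α-C–H (C5) of a 3-alkylfuran, so no phenol protection is needed.
2. The C7=C8 alkene comes from an isopropylidene Wittig on a C7 aldehyde. The C5 stereocentre and the C5–furan bond come from a rhodium/chiral-diene 1,4-addition of furan-3-ylboronic acid to an E-enal.
3. The enal comes from methyl (R)-3-methylglutarate, which supplies C3 with its configuration, by reduction, oxidation and formyl olefination.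
4. No ring is built. The furan arrives intact in step 3; the benzene ring arrives as the quinone in step 5 and is aromatised there.

Assumption: methyl (R)-3-methylglutarate 1 is bought in high ee (it is also available in one step from 3-methylglutaric anhydride by alkaloid-mediated methanolysis).

The target is (3R,5S)-5-[5-(2,5-dihydroxyphenyl)furan-3-yl]-3,8-dimethylnon-7-enoic acid.

## Route

Step 1
Reactants: 1 methyl (R)-3-methylglutarate [(3R)-5-methoxy-3-methyl-5-oxopentanoic acid]
Product: 2 methyl (3R)-5-hydroxy-3-methylpentanoate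
Conditions: BH3·SMe2 (1.1 equiv), THF, −10 °C → rt; MeOH quench; used crude
Reagents that add atoms: none
Why: Chemoselective borane reduction: the free acid is reduced through its acyloxyborane much faster than the methyl ester, so only the acid arm becomes CH2OH and C3 (not α to any carbonyl) keeps its R configuration.

Step 2
Reactants: 2 methyl (3R)-5-hydroxy-3-methylpentanoate; 3 (triphenylphosphoranylidene)acetaldehyde
Product: 5 methyl (3R,5E)-3-methyl-7-oxohept-5-enoate, via aldehyde 4 (not isolated)
Conditions: TEMPO (10 mol%), PhI(OAc)2 (1.05 equiv), CH2Cl2, rt, 3 h; then 3 (1.3 equiv), 40 °C, 16 h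
Reagents that add atoms: (triphenylphosphoranylidene)acetaldehyde 3, O=CC=P(c1ccccc1)(c1ccccc1)c1ccccc1
Why: Oxoammonium (TEMPO/PhI(OAc)2) oxidation stops at aldehyde 4, which is trapped in the same flask by the stabilised formyl ylide in an E-selective Wittig olefination, so neither the lactonisation-prone hydroxy ester nor the labile aldehyde is stored.

Step 3
Reactants: 5 methyl (3R,5E)-3-methyl-7-oxohept-5-enoate; 6 furan-3-ylboronic acid
Product: 7 methyl (3R,5S)-5-(furan-3-yl)-3-methyl-7-oxoheptanoate
Conditions: 6 (2.5 equiv), [RhCl(C2H4)2]2 (2.5 mol%), chiral diene Ph-bod* (2,5-diphenylbicyclo[2.2.2]octa-2,5-diene, 5.5 mol%, the antipode that gives Si-face attack at C5), KOH (0.2 equiv), dioxane/H2O 10:1, 30 °C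
Reagents that add atoms: furan-3-ylboronic acid 6, OB(O)c1ccoc1
Why: Hayashi–Miyaura rhodium-catalysed asymmetric 1,4-addition: the diene-bound furyl–rhodium species adds to the Si face of C5 of the E-enal under catalyst control (the remote C3 centre has little say), which sets C5 as S, and diene ligands favour 1,4- over 1,2-addition to enals.

Step 4
Reactants: 7 methyl (3R,5S)-5-(furan-3-yl)-3-methyl-7-oxoheptanoate; 8 isopropyltriphenylphosphonium iodide
Product: 10 (3R,5S)-5-(furan-3-yl)-3,8-dimethylnon-7-enoic acid, via methyl ester 9 (not isolated)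
Conditions: 8 (1.5 equiv), n-BuLi (1.45 equiv), THF, 0 °C; add 7, −78 → 0 °C; then LiOH (5 equiv), MeOH/H2O, rt; 1 M HCl to pH 4 at 0 °C
Reagents that add atoms: isopropyltriphenylphosphonium iodide 8, CC(C)[P+](c1ccccc1)(c1ccccc1)c1ccccc1.[I-]; lithium hydroxide, [Li+].[OH-]
Why: Wittig olefination with the non-stabilised isopropylidene ylide turns the aldehyde into the trisubstituted C7=C8 alkene (no E/Z issue) while the ester is ignored at low temperature; saponification in the same flask gives the acid, which acid–base extraction frees from Ph3PO, and C5 is β to the aldehyde so it cannot epimerise.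

Step 5
Reactants: 10 (3R,5S)-5-(furan-3-yl)-3,8-dimethylnon-7-enoic acid; 11 1,4-benzoquinone
Product: 13 (3R,5S)-5-[5-(2,5-dihydroxyphenyl)furan-3-yl]-3,8-dimethylnon-7-enoic acid, via furylbenzoquinone 12 (not isolated)
Conditions: 11 (2.2 equiv), (PhO)2P(O)OH (10 mol%), HFIP/CH2Cl2 1:4, 0 °C → rt, Ar, dark; then aq. Na2S2O4, EtOAc
Reagents that add atoms: 1,4-benzoquinone 11, O=C1C=CC(=O)C=C1
Why: Proposed new method: p-benzoquinone acts as the reversed-polarity form of hydroquinone (the ring carbon that is nucleophilic in the phenol is the electrophile here) and, activated by hydrogen bonding from HFIP and the phosphoric acid, is attacked by the furan in a Friedel–Crafts-type conjugate addition, expected at the free C5–H because C2–H is flanked by the α-branched side chain; tautomerisation gives the hydroquinone, the second equivalent of 11 oxidises it to 12 and dithionite returns 13, while the mild acid leaves the prenyl alkene and both stereocentres untouched; the closest known reaction type is the acid-promoted substitutive addition of 2-alkylfurans and of indoles to p-quinones.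

## Compound list
1 | methyl (R)-3-methylglutarate, (3R)-5-methoxy-3-methyl-5-oxopentanoic acid | COC(=O)C[C@H](C)CC(=O)O | starting material
2 | methyl (3R)-5-hydroxy-3-methylpentanoate | COC(=O)C[C@H](C)CCO | intermediate
3 | (triphenylphosphoranylidene)acetaldehyde | O=CC=P(c1ccccc1)(c1ccccc1)c1ccccc1 | starting material
4 | methyl (3R)-3-methyl-5-oxopentanoate | COC(=O)C[C@H](C)CC=O | intermediate
5 | methyl (3R,5E)-3-methyl-7-oxohept-5-enoate | COC(=O)C[C@H](C)C/C=C/C=O | intermediate
6 | furan-3-ylboronic acid | OB(O)c1ccoc1 | starting material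
7 | methyl (3R,5S)-5-(furan-3-yl)-3-methyl-7-oxoheptanoate | COC(=O)C[C@H](C)C[C@@H](CC=O)c1ccoc1 | intermediate
8 | isopropyltriphenylphosphonium iodide | CC(C)[P+](c1ccccc1)(c1ccccc1)c1ccccc1.[I-] | starting material
9 | methyl (3R,5S)-5-(furan-3-yl)-3,8-dimethylnon-7-enoate | COC(=O)C[C@H](C)C[C@@H](CC=C(C)C)c1ccoc1 | intermediate
10 | (3R,5S)-5-(furan-3-yl)-3,8-dimethylnon-7-enoic acid | OC(=O)C[C@H](C)C[C@@H](CC=C(C)C)c1ccoc1 | intermediate
11 | 1,4-benzoquinone | O=C1C=CC(=O)C=C1 | starting material
12 | (3R,5S)-5-[5-(3,6-dioxocyclohexa-1,4-dien-1-yl)furan-3-yl]-3,8-dimethylnon-7-enoic acid | OC(=O)C[C@H](C)C[C@@H](CC=C(C)C)c1coc(C2=CC(=O)C=CC2=O)c1 | intermediate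
13 | (3R,5S)-5-[5-(2,5-dihydroxyphenyl)furan-3-yl]-3,8-dimethylnon-7-enoic acid | CC(C)=CC[C@H](C[C@@H](C)CC(=O)O)c1coc(-c2cc(O)ccc2O)c1 | target

## Step count and risks
Total steps: 5. Longest linear sequence: 5.

Steps most likely to fail:

Step 5 (site of attack on the furan). A 3-alkylfuran is electronically biased towards C2, and only the steric bulk of the branched side chain steers the quinone to C5; a mixture with the 2,3-disubstituted isomer is the main danger, and over-arylation and acid sensitivity of the prenyl–furan pair are lesser ones. The fallback fixes the site by sterically controlled C–H borylation. It sets out from 9 (step 4 is stopped before the LiOH addition and 9 is isolated) and comes back to the route at 13. [Ir(OMe)(cod)]2 with 4,4'-di-tert-butyl-2,2'-bipyridine and B2pin2 in hexane at rt borylates only the unhindered furan α-C–H to give methyl (3R,5S)-3,8-dimethyl-5-[5-(4,4,5,5-tetramethyl-1,3,2-dioxaborolan-2-yl)furan-3-yl]non-7-enoate F1. Suzuki–Miyaura coupling with 2-bromobenzene-1,4-diol (Pd(dppf)Cl2, K3PO4, degassed dioxane/H2O, 60 °C) gives methyl (3R,5S)-5-[5-(2,5-dihydroxyphenyl)furan-3-yl]-3,8-dimethylnon-7-enoate F2. LiOH in degassed THF/H2O with a little Na2S2O4, then acidification to pH 4, gives 13.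

Step 3 (1,4-addition to an enal). Risks are 1,2-addition, aldol loss of the product aldehyde under the basic conditions, protodeboronation of 6 and insufficient ee. The fallback changes the acceptor to an unsaturated Weinreb amide. It sets out from 2 and comes back at 7. 2 is oxidised to 4 as in step 2 and treated in the same flask with diethyl [2-[methoxy(methyl)amino]-2-oxoethyl]phosphonate, LiCl and DBU (Horner–Wadsworth–Emmons) to give methyl (3R,5E)-7-[methoxy(methyl)amino]-3-methyl-7-oxohept-5-enoate F3. Rhodium/chiral-diene addition of 6 as in step 3, at 60 °C, gives methyl (3R,5S)-5-(furan-3-yl)-7-[methoxy(methyl)amino]-3-methyl-7-oxoheptanoate F4. Cp2Zr(H)Cl in THF at rt reduces the amide, and not the ester, to aldehyde 7.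

Step 2 (formyl Wittig in one flask). Risks are lactonisation of 2, slow reaction of the weakly nucleophilic ylide and double homologation to the dienal. The fallback builds the enal by cross-metathesis. It sets out from 2 and comes back at 5. 2 is oxidised (TEMPO/PhI(OAc)2) to 4, which is isolated and methylenated with Ph3P=CH2 (from methyltriphenylphosphonium bromide and KOt-Bu, THF, 0 °C) to give methyl (3R)-3-methylhex-5-enoate F5. Cross-metathesis of this alkene with crotonaldehyde (5 equiv, second-generation Hoveyda–Grubbs catalyst 2 mol%, CH2Cl2, 40 °C) gives E-enal 5.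

## Further compounds
F1 | step 5 | methyl (3R,5S)-3,8-dimethyl-5-[5-(4,4,5,5-tetramethyl-1,3,2-dioxaborolan-2-yl)furan-3-yl]non-7-enoate | COC(=O)C[C@H](C)C[C@@H](CC=C(C)C)c1coc(B2OC(C)(C)C(C)(C)O2)c1
F2 | step 5 | methyl (3R,5S)-5-[5-(2,5-dihydroxyphenyl)furan-3-yl]-3,8-dimethylnon-7-enoate | COC(=O)C[C@H](C)C[C@@H](CC=C(C)C)c1coc(-c2cc(O)ccc2O)c1
F3 | step 3 | methyl (3R,5E)-7-[methoxy(methyl)amino]-3-methyl-7-oxohept-5-enoate | COC(=O)C[C@H](C)C/C=C/C(=O)N(C)OC
F4 | step 3 | methyl (3R,5S)-5-(furan-3-yl)-7-[methoxy(methyl)amino]-3-methyl-7-oxoheptanoate | COC(=O)C[C@H](C)C[C@@H](CC(=O)N(C)OC)c1ccoc1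
F5 | step 2 | methyl (3R)-3-methylhex-5-enoate | COC(=O)C[C@H](C)CC=C
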